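**Plan**
- Retrosynthesis: the eight-membered ring is opened at C19–C20 (ring-closing metathesis, then reduction of that alkene) and at C2–C20 (vinyl coupling to a C2 enol triflate). The C8–C9 bond is then cut: a C9 nitrile anion adds to a C8 aldehyde, and the nitrile is the latent C9 methyl.
- This leaves a trans-decalin nitrile (C9–C19) and a cyclopentane aldehyde (C1–C8). The cyclopentane C3–C7 with its C6 methyl, the two-carbon arm C2/C1 on C3 and C8 on C7 is (R)-carvone with its carbonyl carbon pushed out of the ring, so a photochemical Wolff contraction of the α′-diazo enone builds it.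
- Forward order: cyclopentene by ring contraction (step 4); ring B annulated onto ring C (steps 9–10); union at C8–C9 (step 14); eight-membered ring last (step 21).
- Stereochemistry: carvone's centre steers ketonisation at C7; the cis pair then steers hydroboration (C5, C6); C7 steers Felkin addition (C8). (R)-1-Phenylethylamine sets C12, which controls C17 and C18 (reductive allylation) and C9 (equatorial attack on the planar nitrile anion).

Key step: step 4

Remark: locants C1–C20 are those of the target ring path (C1 vinyl methyl, C2=C3, C4, C5–OH, C6–Me, C7, C8–OH, C9–Me, C10, C11, C12–Me, C13, C14, C15–Me2, C16–C20) and are used for all intermediates; TBS = tert-butyldimethylsilyl.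

**Route**

Step 1
Reactants: 1 (R)-carvone
Product: 3 (R)-5-acetyl-2-methylcyclohex-2-en-1-one, via ozonide 2 (not isolated)
Conditions: O3 (1 equiv, Sudan Red end point), CH2Cl2, −78 °C; Me2S, −78 °C to rt
Reagents that add atoms: ozone, [O-][O+]=O
Why: Ozonolysis with reductive work-up; the electron-rich 1,1-disubstituted isopropenyl alkene should be cleaved well before the electron-poor enone alkene, and the stereocentre is not touched.

Step 2
Reactants: 3 (R)-5-acetyl-2-methylcyclohex-2-en-1-one; 4 ethylene glycol
Product: 5 (R)-2-methyl-5-(2-methyl-1,3-dioxolan-2-yl)cyclohex-2-en-1-one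
Conditions: p-TsOH·H2O (cat.), benzene, reflux, Dean–Stark
Reagents that add atoms: none
Why: Acid-catalysed ketalisation; the saturated methyl ketone is more electrophilic than the conjugated ring ketone, so about one equivalent of diol should mask it selectively.

Step 3
Reactants: 5 ketal enone; 6 4-acetamidobenzenesulfonyl azide
Product: 9 (R)-6-diazo-2-methyl-5-(2-methyl-1,3-dioxolan-2-yl)cyclohex-2-en-1-one, via lithium dienolate 7 (not isolated), via trifluoroacetyl ketone 8 (not isolated)
Conditions: LiHMDS, THF, −78 °C; CF3CO2CH2CF3, −78 °C; then 6, Et3N, H2O (1 equiv), MeCN, rt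
Reagents that add atoms: none
Why: Detrifluoroacetylative Regitz diazo transfer: kinetic α′-deprotonation of the enone, Claisen trifluoroacetylation to activate the CH2, then transfer of N2 from the sulfonyl azide with loss of the trifluoroacetyl group on the sulfonamide.

Step 4
Reactants: 9 α′-diazo enone
Product: 11 methyl (1R,5R)-2-methyl-5-(2-methyl-1,3-dioxolan-2-yl)cyclopent-2-ene-1-carboxylate, via ketene 10 (not isolated)
Conditions: hν (365 nm, Pyrex), degassed MeOH, −40 °C
Reagents that add atoms: methanol, CO
Why: Irradiation expels N2 and the alkenyl carbon C6 shifts from the carbonyl carbon to the diazo carbon (Wolff rearrangement), so the cyclohexenone contracts to the cyclopentenyl ketene 10, whose carbonyl carbon is the future C8; the closest known reaction is the photochemical Wolff ring contraction of cyclic α-diazo ketones with alcohol trapping. The five-membered ring therefore arises by a 1,2-shift that forms C6–C7 (ring contraction), not by a cyclisation. Methanol adds to the ketene, and the resulting ester dienol is protonated at the α-carbon C7 on the face away from the bulky dioxolanyl group on the neighbouring C3, which should place the ester cis to that group. The step needs α- over γ-protonation and cis over trans ketonisation; neutral methanol at low temperature should give the kinetic β,γ-unsaturated cis ester, and the absence of base prevents epimerisation or conjugation. Carvone's single stereocentre (the future sp2 C3) thus relays its configuration to C7.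

Step 5
Reactants: 11 cis cyclopentene ester
Product: 13 methyl (1S,2R,3R,5R)-3-hydroxy-2-methyl-5-(2-methyl-1,3-dioxolan-2-yl)cyclopentane-1-carboxylate, via alkylborane 12 (not isolated)
Conditions: BH3·THF, THF, 0 °C; then 30% H2O2, aq. NaOAc, 0 °C to rt
Reagents that add atoms: hydrogen peroxide, OO
Why: Hydroboration–oxidation: syn addition of B–H from the face opposite the cis ester and dioxolanyl groups, with boron at the less substituted C5 and oxidation with retention, should set the C5 hydroxyl trans and the C6 methyl cis to the C7 ester; the buffered oxidant avoids epimerising C7.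

Step 6
Reactants: 13 hydroxy ester
Product: 14 methyl (1S,2R,3R,5R)-3-(tert-butyldimethylsilyloxy)-2-methyl-5-(2-methyl-1,3-dioxolan-2-yl)cyclopentane-1-carboxylate
Conditions: TBSCl, imidazole, DMF, rt
Reagents that add atoms: tert-butyldimethylsilyl chloride, CC(C)(C)[Si](C)(C)Cl
Why: Standard silylation of a secondary alcohol; the ether has to survive hydride, amide base and mild acid later.

Step 7
Reactants: 14 silyl ether ester
Product: 16 (1S,2R,3R,5R)-3-(tert-butyldimethylsilyloxy)-2-methyl-5-(2-methyl-1,3-dioxolan-2-yl)cyclopentane-1-carbaldehyde, via aluminium hemiacetal 15 (not isolated)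
Conditions: DIBAL-H (1.05 equiv), CH2Cl2, −78 °C; MeOH, then aq. Rochelle salt
Reagents that add atoms: none
Why: Partial DIBAL-H reduction of a methyl ester: the aluminium hemiacetal of this α-branched ester is stable at −78 °C and releases the aldehyde only on work-up, under non-basic conditions that should leave the all-cis C7 centre intact.

Step 8
Reactants: 17 3,3-dimethylcyclohexan-1-one
Product: 19 2,5,5-trimethylcyclohexan-1-one (racemic), via lithium enolate 18 (not isolated)
Conditions: LDA, THF, −78 °C; MeI, −78 to 0 °C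
Reagents that add atoms: iodomethane, CI
Why: Kinetic enolate alkylation; LDA removes a proton from C6, remote from the gem-dimethyl group, rather than from the neopentyl C2, and the racemic centre is deracemised in the next step.

Step 9
Reactants: 19 2,5,5-trimethylcyclohexan-1-one; 20 (R)-1-phenylethylamine; 21 methyl vinyl ketone
Product: 24 (S)-2,5,5-trimethyl-2-(3-oxobutyl)cyclohexan-1-one, via imine 22 (not isolated), via adduct imine 23 (not isolated)
Conditions: p-TsOH (cat.), toluene, reflux, Dean–Stark; 21, THF, rt; 10% aq. AcOH, rt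
Reagents that add atoms: none
Why: Deracemising Michael addition of a chiral imine: the more substituted secondary enamine tautomer of 22 adds to the enone through a compact aza-ene-like transition state on the face anti to the phenyl group, so that, by analogy with 2-methylcyclohexanone, the (R)-amine should give the (S) quaternary centre C12 before hydrolysis releases the auxiliary.

Step 10
Reactants: 24 (S)-diketone
Product: 25 (S)-4a,7,7-trimethyl-4,4a,5,6,7,8-hexahydronaphthalen-2(3H)-one
Conditions: NaOMe (0.2 equiv), MeOH, reflux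
Reagents that add atoms: none
Why: Intramolecular aldol condensation (second stage of a Robinson annulation) of the methyl ketone onto the ring ketone closes ring B as the enone C9(=O)–C18=C17 without touching the quaternary C12.

Step 11
Reactants: 25 (S)-octalone
Product: 27 (1S,4aS,8aS)-4a,7,7-trimethyl-1-(prop-2-en-1-yl)octahydronaphthalen-2(1H)-one, via lithium enolate 26 (not isolated)
Conditions: Li, NH3(l)/THF, t-BuOH (1 equiv), −78 °C; allyl bromide, −78 to −33 °C; then NaOMe (cat.), MeOH, rt
Reagents that add atoms: allyl bromide, C=CCBr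
Why: Birch-type reductive alkylation of an enone: dissolving-metal reduction protonates C17 axially to give the trans ring fusion and leaves the regiodefined C9–C18 enolate, which is allylated at C18; base equilibration should put the allyl group equatorial, because the axial position is 1,3-diaxial to the C12 methyl.

Step 12
Reactants: 27 allyl decalone
Product: 28 1-allyl-4a,7,7-trimethyldecahydronaphthalene-2-carbonitrile (C9 epimer mixture)
Conditions: TosMIC, t-BuOK, DME, EtOH (2 equiv), 0 to 40 °C
Reagents that add atoms: p-toluenesulfonylmethyl isocyanide, Cc1ccc(cc1)S(=O)(=O)C[N+]#[C-]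
Why: Van Leusen reductive cyanation turns the ketone into the nitrile with one added carbon (the future C9 methyl); C9 forms as an epimer mixture that is made planar in step 14, and C18 keeps its equatorial thermodynamic configuration under the basic conditions.

Step 13
Reactants: 28 allyl nitrile
Product: 29 4a,7,7-trimethyl-1-[(E)-prop-1-enyl]decahydronaphthalene-2-carbonitrile (C9 epimer mixture)
Conditions: RuHCl(CO)(PPh3)3 (5 mol %), toluene, 80 °C
Reagents that add atoms: none
Why: Ruthenium hydride catalysed one-position alkene isomerisation (allyl to 1-propenyl, E/Z immaterial) makes C19 the alkene carbon on C18, as metathesis to an eight-membered ring requires; no stereocentre is affected.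

Step 14
Reactants: 29 propenyl nitrile; 16 cyclopentane aldehyde
Product: 31 C8–C9 aldol adduct (8R alcohol; axial C9 nitrile), via lithiated nitrile 30 (not isolated)
Conditions: LDA, THF, −78 to −20 °C; 16, −78 °C; AcOH, −78 °C
Reagents that add atoms: none
Why: Aldol-type addition of a lithiated nitrile to an aldehyde: the planar N-lithio ketene imine should be attacked on its equatorial face, away from the axial hydrogens on C11 and C17, giving quaternary C9 with C8 equatorial and the nitrile axial, while Felkin–Anh approach anti to the C7–C3 bond (the side carrying the bulky dioxolanyl group) should give the 8R alcohol; the cold acidic quench prevents retro-addition.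

Step 15
Reactants: 31 hydroxy nitrile
Product: 32 C8 silyl ether of 31
Conditions: TBSOTf, 2,6-lutidine, CH2Cl2, 0 °C to rt
Reagents that add atoms: tert-butyldimethylsilyl triflate, CC(C)(C)[Si](C)(C)OS(=O)(=O)C(F)(F)F
Why: Silylation with a silyl triflate and a hindered pyridine base reaches the congested C8 alcohol that the chloride would not; the ketal tolerates these conditions at 0 °C.

Step 16
Reactants: 32 bis-silyl nitrile
Product: 34 C9 carbaldehyde, via aluminium imine 33 (not isolated)
Conditions: DIBAL-H, toluene, −78 to 0 °C; then 10% aq. tartaric acid, 0 °C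
Reagents that add atoms: water, O
Why: Partial reduction of a nitrile: DIBAL-H adds once to give an N-aluminio imine that is hydrolysed to the aldehyde on mild acidic work-up, which the ketal and silyl ethers should tolerate for a short time.

Step 17
Reactants: 34 C9 carbaldehyde
Product: 36 C9 methyl compound, via tosylhydrazone 35 (not isolated)
Conditions: TsNHNH2, THF, 50 °C; then catecholborane, CHCl3, 0 °C; NaOAc·3H2O, reflux
Reagents that add atoms: none
Why: Caglioti-type reduction of a tosylhydrazone with catecholborane (hydride addition, acetate-induced loss of sulfinate, loss of N2 from the diazene) turns the neopentyl CHO into the axial C9 methyl under conditions too mild to touch the silyl ethers, ketal or alkene; C9 has no α-hydrogen and keeps its configuration.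

Step 18
Reactants: 36 ketal
Product: 37 C2 methyl ketone
Conditions: PPTS, acetone/H2O (10:1), 55 °C
Reagents that add atoms: water, O
Why: Acid-catalysed ketal hydrolysis unmasks the methyl ketone while the secondary silyl ethers survive; any epimerisation at C3 is irrelevant because C3 becomes sp2 in the next step.

Step 19
Reactants: 37 methyl ketone
Product: 38 (Z)-C2 enol triflate (OTf cis to C7; C1 methyl cis to C4)
Conditions: Tf2O, 2,6-di-tert-butyl-4-methylpyridine, CH2Cl2, 0 °C to rt
Reagents that add atoms: triflic anhydride, O=S(=O)(OS(=O)(=O)C(F)(F)F)C(F)(F)F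
Why: Enol triflation with Tf2O and a hindered pyridine goes through the O-triflyl oxocarbenium ion and Saytzeff loss of the methine proton, so an α-branched methyl ketone should give mainly the tetrasubstituted vinyl triflate; allylic 1,3-strain should place the smaller triflyloxy group cis to the branched C7 and the methyl cis to C4H2, the geometry the ring needs.

Step 20
Reactants: 38 enol triflate
Product: 39 C2-vinyl diene (C20 cis to C7)
Conditions: tributyl(vinyl)stannane, Pd(PPh3)4 (5 mol %), LiCl, THF, 65 °C
Reagents that add atoms: tributyl(vinyl)stannane, C=C[Sn](CCCC)(CCCC)CCCC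
Why: Stille coupling of a vinyl triflate (chloride-promoted) proceeds with retention of alkene geometry and installs C20 cis to C7.

Step 21
Reactants: 39 diene
Product: 40 tetracyclic diene (C2=C3 and cis C19=C20)
Conditions: Grubbs II (10 mol %), toluene (2 mM), 80 °C
Reagents that add atoms: none
Why: Diene–ene ring-closing metathesis: the ruthenium carbene engages the terminal vinyl and the propenyl group, expels propene and closes the eight-membered ring as the cis C19=C20 alkene, the tetrasubstituted C2=C3 bond being inert; the equatorial, mutually gauche C8 and C19 bonds on the decalin pre-organise the closure.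

Step 22
Reactants: 40 tetracyclic diene
Product: 41 5,8-bis-silyl ether of the target
Conditions: 2-nitrobenzenesulfonylhydrazide, Et3N, CH2Cl2, rt
Reagents that add atoms: none
Why: Diimide reduction (concerted syn transfer of two hydrogens) is highly sensitive to alkene substitution, so the cis-disubstituted C19=C20 bond should be saturated while the tetrasubstituted C2=C3 bond is left.

Step 23
Reactants: 41 bis-silyl ether
Product: 42 target diol CNP0213887.1
Conditions: TBAF, THF, 60 °C
Reagents that add atoms: none
Why: Fluoride-mediated cleavage of both silyl ethers releases the C5 and C8 alcohols without affecting the alkene or any stereocentre.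

**Compound list**

1 | (R)-carvone | CC1=CC[C@@H](C(C)=C)CC1=O | starting material
2 | ozonide of 1 at the isopropenyl group (1,2,4-trioxolane; not isolated) | CC1=CC[C@@H](C2(C)OCOO2)CC1=O | intermediate
3 | (R)-5-acetyl-2-methylcyclohex-2-en-1-one | CC1=CC[C@@H](C(C)=O)CC1=O | intermediate
4 | ethylene glycol | OCCO | starting material
5 | (R)-2-methyl-5-(2-methyl-1,3-dioxolan-2-yl)cyclohex-2-en-1-one | CC1=CC[C@@H](C2(C)OCCO2)CC1=O | intermediate
6 | 4-acetamidobenzenesulfonyl azide | CC(=O)Nc1ccc(cc1)S(=O)(=O)N=[N+]=[N-] | starting material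
7 | lithium α′-dienolate of 5 (not isolated) | [Li+].[O-]C1=C[C@H](C2(C)OCCO2)CC=C1C | intermediate
8 | 6-trifluoroacetyl derivative of 5 (C6 enolised; not isolated) | CC1=CC[C@@H](C2(C)OCCO2)C(C(=O)C(F)(F)F)C1=O | intermediate
9 | (R)-6-diazo-2-methyl-5-(2-methyl-1,3-dioxolan-2-yl)cyclohex-2-en-1-one | CC1=CC[C@@H](C2(C)OCCO2)C(=[N+]=[N-])C1=O | intermediate
10 | ring-contracted cyclopentenyl ketene (C8 ketene on C7; not isolated) | O=C=C1C(C)=CC[C@H]1C1(C)OCCO1 | intermediate
11 | methyl (1R,5R)-2-methyl-5-(2-methyl-1,3-dioxolan-2-yl)cyclopent-2-ene-1-carboxylate (ester and dioxolanyl cis) | COC(=O)[C@H]1C(C)=CC[C@H]1C1(C)OCCO1 | intermediate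
12 | C5 alkylborane from 11 (boron trans to ester; not isolated) | COC(=O)[C@H]1[C@@H](C)[C@H](B)C[C@H]1C1(C)OCCO1 | intermediate
13 | methyl (1S,2R,3R,5R)-3-hydroxy-2-methyl-5-(2-methyl-1,3-dioxolan-2-yl)cyclopentane-1-carboxylate | COC(=O)[C@H]1[C@@H](C)[C@H](O)C[C@H]1C1(C)OCCO1 | intermediate
14 | methyl (1S,2R,3R,5R)-3-(tert-butyldimethylsilyloxy)-2-methyl-5-(2-methyl-1,3-dioxolan-2-yl)cyclopentane-1-carboxylate | COC(=O)[C@H]1[C@@H](C)[C@H](O[Si](C)(C)C(C)(C)C)C[C@H]1C1(C)OCCO1 | intermediate
15 | diisobutylaluminium hemiacetal of 14 (not isolated) | COC(O[Al](CC(C)C)CC(C)C)[C@H]1[C@@H](C)[C@H](O[Si](C)(C)C(C)(C)C)C[C@H]1C1(C)OCCO1 | intermediate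
16 | (1S,2R,3R,5R)-3-(tert-butyldimethylsilyloxy)-2-methyl-5-(2-methyl-1,3-dioxolan-2-yl)cyclopentane-1-carbaldehyde (C8 aldehyde) | O=C[C@H]1[C@@H](C)[C@H](O[Si](C)(C)C(C)(C)C)C[C@H]1C1(C)OCCO1 | intermediate
17 | 3,3-dimethylcyclohexan-1-one | CC1(C)CCCC(=O)C1 | starting material
18 | lithium 5,5-dimethylcyclohex-1-en-1-olate (not isolated) | [Li+].[O-]C1=CCCC(C)(C)C1 | intermediate
19 | 2,5,5-trimethylcyclohexan-1-one (racemic) | CC1CCC(C)(C)CC1=O | intermediate
20 | (R)-1-phenylethylamine | C[C@@H](N)c1ccccc1 | starting material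
21 | methyl vinyl ketone | CC(=O)C=C | starting material
22 | imine of 19 with 20 (not isolated) | CC1CCC(C)(C)CC1=N[C@H](C)c1ccccc1 | intermediate
23 | Michael adduct imine with (S) quaternary carbon (not isolated) | CC(=O)CC[C@]1(C)CCC(C)(C)CC1=N[C@H](C)c1ccccc1 | intermediate
24 | (S)-2,5,5-trimethyl-2-(3-oxobutyl)cyclohexan-1-one | CC(=O)CC[C@]1(C)CCC(C)(C)CC1=O | intermediate
25 | (S)-4a,7,7-trimethyl-4,4a,5,6,7,8-hexahydronaphthalen-2(3H)-one | O=C1CC[C@]2(C)CCC(C)(C)CC2=C1 | intermediate
26 | lithium C9–C18 enolate of the trans-decalone (not isolated) | [Li+].[O-]C1=C[C@@H]2CC(C)(C)CC[C@@]2(C)CC1 | intermediate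
27 | (1S,4aS,8aS)-4a,7,7-trimethyl-1-(prop-2-en-1-yl)octahydronaphthalen-2(1H)-one (trans-fused, allyl equatorial) | C=CC[C@@H]1C(=O)CC[C@]2(C)CCC(C)(C)C[C@@H]12 | intermediate
28 | 1-allyl-4a,7,7-trimethyldecahydronaphthalene-2-carbonitrile (ring centres as in 27; epimer mixture at the nitrile carbon C9) | C=CC[C@@H]1C(C#N)CC[C@]2(C)CCC(C)(C)C[C@@H]12 | intermediate
29 | 4a,7,7-trimethyl-1-[(E)-prop-1-enyl]decahydronaphthalene-2-carbonitrile (ring centres as in 27; C9 epimer mixture) | C/C=C/[C@@H]1C(C#N)CC[C@]2(C)CCC(C)(C)C[C@@H]12 | intermediate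
30 | N-lithio ketene imine of 29 (C9 planar; not isolated) | [Li+].[N-]=C=C1CC[C@]2(C)CCC(C)(C)C[C@H]2[C@@H]1/C=C/C | intermediate
31 | aldol adduct: 8R alcohol, quaternary C9 with axial nitrile and equatorial C8, cyclopentane as in 16, decalin as in 29 | CC1(OCCO1)[C@@H]1C[C@@H](O[Si](C)(C)C(C)(C)C)[C@H](C)[C@@H]1[C@@H](O)[C@@]1(C#N)CC[C@]2(C)CCC(C)(C)C[C@H]2[C@@H]1/C=C/C | intermediate
32 | C8 TBS ether of 31 | CC1(OCCO1)[C@@H]1C[C@@H](O[Si](C)(C)C(C)(C)C)[C@H](C)[C@@H]1[C@@H](O[Si](C)(C)C(C)(C)C)[C@@]1(C#N)CC[C@]2(C)CCC(C)(C)C[C@H]2[C@@H]1/C=C/C | intermediate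
33 | N-(diisobutylaluminio) imine from 32 (not isolated) | CC1(OCCO1)[C@@H]1C[C@@H](O[Si](C)(C)C(C)(C)C)[C@H](C)[C@@H]1[C@@H](O[Si](C)(C)C(C)(C)C)[C@@]1(C=N[Al](CC(C)C)CC(C)C)CC[C@]2(C)CCC(C)(C)C[C@H]2[C@@H]1/C=C/C | intermediate
34 | C9 carbaldehyde (axial CHO in place of the nitrile of 32) | CC1(OCCO1)[C@@H]1C[C@@H](O[Si](C)(C)C(C)(C)C)[C@H](C)[C@@H]1[C@@H](O[Si](C)(C)C(C)(C)C)[C@@]1(C=O)CC[C@]2(C)CCC(C)(C)C[C@H]2[C@@H]1/C=C/C | intermediate
35 | tosylhydrazone of 34 (not isolated) | CC1(OCCO1)[C@@H]1C[C@@H](O[Si](C)(C)C(C)(C)C)[C@H](C)[C@@H]1[C@@H](O[Si](C)(C)C(C)(C)C)[C@@]1(C=NNS(=O)(=O)c3ccc(C)cc3)CC[C@]2(C)CCC(C)(C)C[C@H]2[C@@H]1/C=C/C | intermediate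
36 | C9 methyl compound: 5,8-bis-TBS ether with C3 dioxolanyl arm and C18 propenyl | CC1(OCCO1)[C@@H]1C[C@@H](O[Si](C)(C)C(C)(C)C)[C@H](C)[C@@H]1[C@@H](O[Si](C)(C)C(C)(C)C)[C@@]1(C)CC[C@]2(C)CCC(C)(C)C[C@H]2[C@@H]1/C=C/C | intermediate
37 | C2 methyl ketone (acetyl on C3) from 36 | CC(=O)[C@@H]1C[C@@H](O[Si](C)(C)C(C)(C)C)[C@H](C)[C@@H]1[C@@H](O[Si](C)(C)C(C)(C)C)[C@@]1(C)CC[C@]2(C)CCC(C)(C)C[C@H]2[C@@H]1/C=C/C | intermediate
38 | (Z)-C2 enol triflate, C2=C3 tetrasubstituted, OTf cis to C7 | C/C(OS(=O)(=O)C(F)(F)F)=C1\C[C@@H](O[Si](C)(C)C(C)(C)C)[C@H](C)[C@@H]1[C@@H](O[Si](C)(C)C(C)(C)C)[C@@]1(C)CC[C@]2(C)CCC(C)(C)C[C@H]2[C@@H]1/C=C/C | intermediate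
39 | C2-vinyl diene, vinyl (C20) cis to C7 | C/C(C=C)=C1\C[C@@H](O[Si](C)(C)C(C)(C)C)[C@H](C)[C@@H]1[C@@H](O[Si](C)(C)C(C)(C)C)[C@@]1(C)CC[C@]2(C)CCC(C)(C)C[C@H]2[C@@H]1/C=C/C | intermediate
40 | tetracyclic 5-8-6-6 diene (C2=C3 and cis C19=C20), 5,8-bis-TBS ether | C/C1=C2\C[C@@H](O[Si](C)(C)C(C)(C)C)[C@H](C)[C@@H]2[C@@H](O[Si](C)(C)C(C)(C)C)[C@@]2(C)CC[C@]3(C)CCC(C)(C)C[C@H]3[C@@H]2/C=C\1 | intermediate
41 | 5,8-bis-TBS ether of the target | C/C1=C2\C[C@@H](O[Si](C)(C)C(C)(C)C)[C@H](C)[C@@H]2[C@@H](O[Si](C)(C)C(C)(C)C)[C@@]2(C)CC[C@]3(C)CCC(C)(C)C[C@H]3[C@@H]2CC1 | intermediate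
42 | CNP0213887.1, (5R,6R,7S,8R,9S,12S,17S,18S)-diol | C/C1=C2\C[C@@H](O)[C@H](C)[C@@H]2[C@@H](O)[C@@]2(C)CC[C@]3(C)CCC(C)(C)C[C@H]3[C@@H]2CC1 | target

**Step count**
Total: 23 steps. Longest linear sequence: 17 steps (steps 1–7, then 14–23); the decalin branch is 6 steps (8–13).

**Steps most likely to fail**

Most at risk is step 19. Triflation may occur on the methyl side, or with the triflyloxy group trans to C7, so that the wrong regio- or geometric isomer dominates. In that case the alkene would be made inside the closed ring, where geometry is enforced. Starting from ketone 37, vinylmagnesium bromide with CeCl3 (THF, −78 °C) would give the tertiary allylic alcohol F2. Ring-closing metathesis (Grubbs II, dilute toluene) would join its vinyl group to the C18 propenyl group and give the cyclooctenol F3. Dehydration of this tertiary allylic alcohol with Burgess reagent, removing the C3 hydrogen, would give diene 40, where the route is rejoined.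

Second is step 14. The basic nitrile anion may remove the C7 proton of the aldehyde (enolisation and epimerisation) instead of adding, or facial selectivity at C8 and C9 may be poor. The fallback sets out from nitrile 29, which would be converted (LDA, then TBSCl) into the N-silyl ketene imine F1. This neutral nucleophile would add to aldehyde 16 in a Mukaiyama-type aldol under Lewis-base activation (SiCl4 with a phosphoramide, CH2Cl2, −78 °C) through an open transition state, and aqueous work-up returns to hydroxy nitrile 31.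

Third is step 21. The conjugated diene may react sluggishly and oligomerise by cross-metathesis before the medium ring closes. The ring would then be closed by sp2–sp3 coupling. Starting from triflate 38, ethenolysis (Hoveyda–Grubbs II, ethylene, CH2Cl2) would trim the propenyl group to give the C18-vinyl triflate F4. 9-BBN would hydroborate the vinyl group to the B-alkyl borane F5. Intramolecular B-alkyl Suzuki–Miyaura coupling (Pd(dppf)Cl2, AsPh3, Cs2CO3, DMF/THF/H2O, high dilution) would form C2–C20 and give bis-silyl ether 41 directly, bypassing steps 20–22.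

Further compounds
F1 | step 14 | N-(tert-butyldimethylsilyl) ketene imine of nitrile 29 | CC(C)(C)[Si](C)(C)N=C=C1CC[C@]2(C)CCC(C)(C)C[C@H]2[C@@H]1/C=C/C
F2 | step 19 | tertiary allylic alcohol from 37 and vinylmagnesium bromide (C2 epimers) | C=CC(C)(O)[C@@H]1C[C@@H](O[Si](C)(C)C(C)(C)C)[C@H](C)[C@@H]1[C@@H](O[Si](C)(C)C(C)(C)C)[C@@]1(C)CC[C@]2(C)CCC(C)(C)C[C@H]2[C@@H]1/C=C/C
F3 | step 19 | tetracyclic cyclooctenol (C2 tertiary alcohol, cis C19=C20, C3–H) | CC1(O)[C@@H]2C[C@@H](O[Si](C)(C)C(C)(C)C)[C@H](C)[C@@H]2[C@@H](O[Si](C)(C)C(C)(C)C)[C@@]2(C)CC[C@]3(C)CCC(C)(C)C[C@H]3[C@@H]2/C=C\1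
F4 | step 21 | C18-vinyl analogue of enol triflate 38 | C/C(OS(=O)(=O)C(F)(F)F)=C1\C[C@@H](O[Si](C)(C)C(C)(C)C)[C@H](C)[C@@H]1[C@@H](O[Si](C)(C)C(C)(C)C)[C@@]1(C)CC[C@]2(C)CCC(C)(C)C[C@H]2[C@@H]1C=C
F5 | step 21 | B-(C20-alkyl)-9-borabicyclo[3.3.1]nonane from F4 | C/C(OS(=O)(=O)C(F)(F)F)=C1\C[C@@H](O[Si](C)(C)C(C)(C)C)[C@H](C)[C@@H]1[C@@H](O[Si](C)(C)C(C)(C)C)[C@@]1(C)CC[C@]2(C)CCC(C)(C)C[C@H]2[C@@H]1CCB1C2CCCC1CCC2
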